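**Retrosynthetic overview**

1. Target ← one basic global deprotection of a cyclised precursor that carries three phenolic silyl ethers and two acetates; the three flavone rings are bought as luteolin, so the cyclohexane is the only ring the route forms.
2. Cyclohexane ← cation–allylsilane (SE2′) ring closure joining the gem-dimethyl carbon to the ring CH that carries the flavonylmethyl group, from an acyclic (E)-allylsilane with a tertiary methyl ether and one (S)-acetoxy stereocentre.
3. Acyclic precursor ← sp3–sp2 Suzuki–Miyaura union of a luteolin-6-ylmethyl boronate with an (E)-alkenyl iodide, then O-acetylation; the alkene geometry never passes through a π-allyl species.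
4. Alkenyl iodide ← one-pot Cu-catalysed anti-carbomagnesiation (Me3SiCH2MgCl)/iodination of an (S)-propargylic alcohol (Noyori transfer hydrogenation of an ynone); boronate ← 5-OH-directed C6 iodination of silylated luteolin and borylmethyl Negishi coupling.
5. Enabling feature: the exocyclic methylene sits on the ring carbon between the carbinol carbon and the ring CH, so it is the trace of a CH2SiMe3 group whose γ-carbon is that CH; the adjacent gem-dimethyl ring carbon is the trace of a tertiary cation; the carbinol carbon, 1,3 to the new CH stereocentre, controls the face.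

Key step: step 13

Assumption: luteolin, 3-methoxy-3-methylbutan-1-ol, 3-(trimethylsilyl)prop-2-ynal, (trimethylsilyl)methylmagnesium chloride solution and 2-(iodomethyl)-4,4,5,5-tetramethyl-1,3,2-dioxaborolane are taken as commercial; both stereocentres of the target are S as read from the given SMILES (ring CH and carbinol 1,3-trans).

**Route**

Step 1
Reactants: 1 3-methoxy-3-methylbutan-1-ol
Product: 2 1-bromo-3-methoxy-3-methylbutane
Conditions: CBr4, PPh3, CH2Cl2, 0 °C to rt
Reagents that add atoms: carbon tetrabromide, BrC(Br)(Br)Br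
Why: Appel reaction of a primary alcohol under neutral conditions, which leave the tertiary methyl ether (the later cation source) untouched.

Step 2
Reactants: 2 1-bromo-3-methoxy-3-methylbutane; 3 3-(trimethylsilyl)prop-2-ynal
Product: 5 rac-6-methoxy-6-methyl-1-(trimethylsilyl)hept-1-yn-3-ol, via Grignard reagent 4 (not isolated)
Conditions: Mg, THF, 40 °C; then 3, −78 to 0 °C; NH4Cl aq
Reagents that add atoms: none
Why: Grignard 1,2-addition to an ynal; the γ-methoxy Grignard reagent is stable because methoxide is too poor a leaving group for cyclopropane formation.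

Step 3
Reactants: 5 rac-6-methoxy-6-methyl-1-(trimethylsilyl)hept-1-yn-3-ol
Product: 6 6-methoxy-6-methyl-1-(trimethylsilyl)hept-1-yn-3-one
Conditions: Dess–Martin periodinane, NaHCO3, CH2Cl2, 0 °C to rt
Reagents that add atoms: none
Why: Dess–Martin oxidation of a secondary propargylic alcohol under buffered conditions that spare the alkynylsilane and the tertiary ether.

Step 4
Reactants: 6 6-methoxy-6-methyl-1-(trimethylsilyl)hept-1-yn-3-one
Product: 7 (S)-6-methoxy-6-methyl-1-(trimethylsilyl)hept-1-yn-3-ol
Conditions: RuCl[(S,S)-TsDPEN](p-cymene) (1 mol%), KOH (1 mol%), iPrOH, rt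
Reagents that add atoms: none
Why: Noyori asymmetric transfer hydrogenation of an alkynyl ketone, in which the alkyne takes the place of the aryl group of an aryl ketone, so the (S,S)-catalyst should give the (S)-propargylic alcohol.

Step 5
Reactants: 7 (S)-6-methoxy-6-methyl-1-(trimethylsilyl)hept-1-yn-3-ol
Product: 8 (S)-6-methoxy-6-methylhept-1-yn-3-ol
Conditions: K2CO3, MeOH, rt
Reagents that add atoms: none
Why: Base-mediated protodesilylation of the alkynylsilane; the alcohol, the ether and the stereocentre are inert.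

Step 6
Reactants: 8 (S)-6-methoxy-6-methylhept-1-yn-3-ol; 9 (trimethylsilyl)methylmagnesium chloride
Product: 11 (1E,3S)-1-iodo-6-methoxy-6-methyl-2-[(trimethylsilyl)methyl]hept-1-en-3-ol, via cyclic alkenylmagnesium alkoxide 10 (not isolated)
Conditions: 9 (3 equiv), CuI (10 mol%), THF, 0 °C to reflux; then I2, THF, −40 °C; Na2S2O3/NH4Cl aq
Reagents that add atoms: iodine, [I][I]
Why: Copper-catalysed, magnesium-alkoxide-directed anti-carbomagnesiation of a terminal propargylic alcohol puts CH2SiMe3 on the carbinol-bearing alkyne carbon and magnesium on the terminus inside a five-membered chelate, so iodinolysis with retention gives the alkenyl iodide with iodine cis to the carbinol carbon, the geometry the ring closure needs.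

Step 7
Reactants: 12 luteolin
Product: 13 7,3',4'-tris-O-(tert-butyldimethylsilyl)luteolin (5-OH free)
Conditions: TBSCl (3.3 equiv), imidazole, DMF, 0 °C to rt
Reagents that add atoms: tert-butyldimethylsilyl chloride, CC(C)(C)[Si](C)(C)Cl
Why: Silylation takes the three free phenols, while the 5-OH, hydrogen-bonded to the chromone carbonyl and poorly nucleophilic, stays free as is usual for 5-hydroxyflavones.

Step 8
Reactants: 13 7,3',4'-tris-O-(tert-butyldimethylsilyl)luteolin
Product: 14 6-iodo-7,3',4'-tris-O-(tert-butyldimethylsilyl)luteolin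
Conditions: BnMe3N·ICl2 (1.1 equiv), CaCO3, CH2Cl2/MeOH, rt
Reagents that add atoms: benzyltrimethylammonium dichloroiodate, C[N+](C)(C)Cc1ccccc1.Cl[I-]Cl
Why: Electrophilic aromatic iodination of a 5-hydroxy-7-oxygenated flavone with this reagent goes ortho to the free chelated 5-OH, at C6 and not at C8 (the regiochemistry known for 5-hydroxy-7-alkoxyflavones), while CaCO3 buffers the HCl.

Step 9
Reactants: 14 6-iodo-7,3',4'-tris-O-(tert-butyldimethylsilyl)luteolin
Product: 15 5-O-acetyl-6-iodo-7,3',4'-tris-O-(tert-butyldimethylsilyl)luteolin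
Conditions: Ac2O, Et3N, DMAP, CH2Cl2, rt
Reagents that add atoms: acetic anhydride, CC(=O)OC(C)=O
Why: DMAP-catalysed acylation caps the hindered chelated 5-OH so that no free phenol flanks the future benzylic position during the coupling and Lewis acid steps.

Step 10
Reactants: 15 5-O-acetyl-6-iodo-7,3',4'-tris-O-(tert-butyldimethylsilyl)luteolin; 16 2-(iodomethyl)-4,4,5,5-tetramethyl-1,3,2-dioxaborolane
Product: 18 5-O-acetyl-6-[(pinacolatoboryl)methyl]-7,3',4'-tris-O-(tert-butyldimethylsilyl)luteolin, via borylmethylzinc iodide 17 (not isolated)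
Conditions: 16, Zn dust, THF, 25 °C; then 15, Pd(OAc)2, SPhos, THF, 50 °C
Reagents that add atoms: none
Why: Negishi coupling of an aryl iodide with the α-boryl alkylzinc reagent (a known route to benzylic pinacol boronates) installs the benzylic carbon with a boron handle, and the neutral zinc reagent tolerates the aryl acetate, the silyl ethers and the chromone.

Step 11
Reactants: 18 5-O-acetyl-6-[(pinacolatoboryl)methyl]-7,3',4'-tris-O-(tert-butyldimethylsilyl)luteolin; 11 (1E,3S)-1-iodo-6-methoxy-6-methyl-2-[(trimethylsilyl)methyl]hept-1-en-3-ol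
Product: 19 5-O-acetyl-6-{(2E,4S)-4-hydroxy-7-methoxy-7-methyl-3-[(trimethylsilyl)methyl]oct-2-en-1-yl}-7,3',4'-tris-O-(tert-butyldimethylsilyl)luteolin
Conditions: PdCl2(dppf) (5 mol%), Ag2O, K2CO3, THF, 60 °C
Reagents that add atoms: none
Why: sp3–sp2 Suzuki–Miyaura coupling of a benzylic pinacol boronate with an alkenyl iodide under non-aqueous Ag2O promotion retains the alkene geometry; the allylic hydroxyl is left free here because an allylic acetate next to the CH2SiMe3 group would be ionised by zerovalent palladium.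

Step 12
Reactants: 19 5-O-acetyl-6-{(2E,4S)-4-hydroxy-7-methoxy-7-methyl-3-[(trimethylsilyl)methyl]oct-2-en-1-yl}-7,3',4'-tris-O-(tert-butyldimethylsilyl)luteolin
Product: 20 5-O-acetyl-6-{(2E,4S)-4-acetoxy-7-methoxy-7-methyl-3-[(trimethylsilyl)methyl]oct-2-en-1-yl}-7,3',4'-tris-O-(tert-butyldimethylsilyl)luteolin
Conditions: Ac2O, pyridine, DMAP (cat.), CH2Cl2, 0 °C to rt
Reagents that add atoms: acetic anhydride, CC(=O)OC(C)=O
Why: Standard acylation of the secondary allylic alcohol removes the hydroxyl as an internal nucleophile (it would trap the cation as a 2,2-dimethyloxolane) and gives a group that later leaves together with the aryl protecting groups.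

Step 13
Reactants: 20 5-O-acetyl-6-{(2E,4S)-4-acetoxy-7-methoxy-7-methyl-3-[(trimethylsilyl)methyl]oct-2-en-1-yl}-7,3',4'-tris-O-(tert-butyldimethylsilyl)luteolin
Product: 21 5-O-acetyl-6-{[(1S,3S)-3-acetoxy-6,6-dimethyl-2-methylidenecyclohexyl]methyl}-7,3',4'-tris-O-(tert-butyldimethylsilyl)luteolin
Conditions: TiCl4 (5 equiv), 2,6-di-tert-butyl-4-methylpyridine, CH2Cl2, −78 °C; NaHCO3 aq at −78 °C
Reagents that add atoms: none
Why: TiCl4 ionises the tertiary methyl ether (no proton is released) to the tertiary cation at the gem-dimethyl carbon, the γ-carbon of the allylsilane (the alkene CH that carries the flavonylmethyl group) attacks it, and the tertiary β-silyl cation so formed loses Me3Si to chloride, which fixes the new alkene as the exocyclic methylene (anti SE2′). The closest known reaction type is the allylsilane-terminated cation–olefin cyclisation (intramolecular Hosomi–Sakurai-type tert-alkylation), which gives 2-methylidene-3,3-dimethylcyclohexane units from tertiary cations. The cyclohexane closes in the 6-endo mode with respect to the nucleophilic alkene through a chair; the 5-exo alternative would join two fully substituted carbons and give a cation without β-silicon stabilisation. The new ring CH stereocentre is set by 1,3-induction from the (S)-acetoxy carbon: on the (E)-alkene the flavonylmethyl group is cis to that carbon and therefore becomes axial, so the acetoxy group takes the equatorial position to avoid allylic 1,3-strain with it and a syn-pentane contact with the SiMe3 group on the face opposite to the cation, which should give the 1,3-trans (1S,3S) product. The step needs chemoselective ionisation (the tertiary ether is the best cation source, and the ester at the carbinol is a poor donor that cannot trap the cation as an oxolane), C–C bond formation before protodesilylation (aprotic cation generation and the hindered pyridine) and survival of the aryl silyl ethers (−78 °C, short contact).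

Step 14
Reactants: 21 5-O-acetyl-6-{[(1S,3S)-3-acetoxy-6,6-dimethyl-2-methylidenecyclohexyl]methyl}-7,3',4'-tris-O-(tert-butyldimethylsilyl)luteolin
Product: 22 target
Conditions: K2CO3, MeOH/THF, rt, argon; then pH 6 phosphate buffer
Reagents that add atoms: none
Why: Base-mediated methanolysis cleaves the three phenolic silyl ethers and both acetates in one operation and avoids the acid that would add a flanking phenol to the exocyclic alkene; no stereocentre is touched.

**Compound list**

1 | 3-methoxy-3-methylbutan-1-ol | COC(C)(C)CCO | starting material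
2 | 1-bromo-3-methoxy-3-methylbutane | COC(C)(C)CCBr | intermediate
3 | 3-(trimethylsilyl)prop-2-ynal | C[Si](C)(C)C#CC=O | starting material
4 | (3-methoxy-3-methylbutyl)magnesium bromide | COC(C)(C)CC[Mg]Br | intermediate
5 | rac-6-methoxy-6-methyl-1-(trimethylsilyl)hept-1-yn-3-ol | C[Si](C)(C)C#CC(O)CCC(C)(C)OC | intermediate
6 | 6-methoxy-6-methyl-1-(trimethylsilyl)hept-1-yn-3-one | C[Si](C)(C)C#CC(=O)CCC(C)(C)OC | intermediate
7 | (S)-6-methoxy-6-methyl-1-(trimethylsilyl)hept-1-yn-3-ol | C[Si](C)(C)C#C[C@@H](O)CCC(C)(C)OC | intermediate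
8 | (S)-6-methoxy-6-methylhept-1-yn-3-ol | C#C[C@@H](O)CCC(C)(C)OC | intermediate
9 | (trimethylsilyl)methylmagnesium chloride | C[Si](C)(C)C[Mg]Cl | starting material
10 | (5S)-5-(3-methoxy-3-methylbutyl)-4-[(trimethylsilyl)methyl]-2,5-dihydro-1,2-oxamagnesole (cyclic alkenylmagnesium alkoxide) | C[Si](C)(C)CC1=C[Mg]O[C@H]1CCC(C)(C)OC | intermediate
11 | (1E,3S)-1-iodo-6-methoxy-6-methyl-2-[(trimethylsilyl)methyl]hept-1-en-3-ol | C[Si](C)(C)C/C(=C/I)[C@@H](O)CCC(C)(C)OC | intermediate
12 | luteolin | O=c1cc(-c2ccc(O)c(O)c2)oc2cc(O)cc(O)c12 | starting material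
13 | 7,3',4'-tris-O-(tert-butyldimethylsilyl)luteolin | O=c1cc(-c2ccc(O[Si](C)(C)C(C)(C)C)c(O[Si](C)(C)C(C)(C)C)c2)oc2cc(O[Si](C)(C)C(C)(C)C)cc(O)c12 | intermediate
14 | 6-iodo-7,3',4'-tris-O-(tert-butyldimethylsilyl)luteolin | Ic1c(O[Si](C)(C)C(C)(C)C)cc2oc(-c3ccc(O[Si](C)(C)C(C)(C)C)c(O[Si](C)(C)C(C)(C)C)c3)cc(=O)c2c1O | intermediate
15 | 5-O-acetyl-6-iodo-7,3',4'-tris-O-(tert-butyldimethylsilyl)luteolin | Ic1c(O[Si](C)(C)C(C)(C)C)cc2oc(-c3ccc(O[Si](C)(C)C(C)(C)C)c(O[Si](C)(C)C(C)(C)C)c3)cc(=O)c2c1OC(C)=O | intermediate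
16 | 2-(iodomethyl)-4,4,5,5-tetramethyl-1,3,2-dioxaborolane | ICB1OC(C)(C)C(C)(C)O1 | starting material
17 | [(4,4,5,5-tetramethyl-1,3,2-dioxaborolan-2-yl)methyl]zinc iodide | I[Zn]CB1OC(C)(C)C(C)(C)O1 | intermediate
18 | 5-O-acetyl-6-[(pinacolatoboryl)methyl]-7,3',4'-tris-O-(tert-butyldimethylsilyl)luteolin | CC1(C)OB(Cc2c(O[Si](C)(C)C(C)(C)C)cc3oc(-c4ccc(O[Si](C)(C)C(C)(C)C)c(O[Si](C)(C)C(C)(C)C)c4)cc(=O)c3c2OC(C)=O)OC1(C)C | intermediate
19 | 5-O-acetyl-6-{(2E,4S)-4-hydroxy-7-methoxy-7-methyl-3-[(trimethylsilyl)methyl]oct-2-en-1-yl}-7,3',4'-tris-O-(tert-butyldimethylsilyl)luteolin | C[Si](C)(C)C/C(=C/Cc1c(O[Si](C)(C)C(C)(C)C)cc2oc(-c3ccc(O[Si](C)(C)C(C)(C)C)c(O[Si](C)(C)C(C)(C)C)c3)cc(=O)c2c1OC(C)=O)[C@H](CCC(C)(C)OC)O | intermediate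
20 | 5-O-acetyl-6-{(2E,4S)-4-acetoxy-7-methoxy-7-methyl-3-[(trimethylsilyl)methyl]oct-2-en-1-yl}-7,3',4'-tris-O-(tert-butyldimethylsilyl)luteolin | C[Si](C)(C)C/C(=C/Cc1c(O[Si](C)(C)C(C)(C)C)cc2oc(-c3ccc(O[Si](C)(C)C(C)(C)C)c(O[Si](C)(C)C(C)(C)C)c3)cc(=O)c2c1OC(C)=O)[C@H](CCC(C)(C)OC)OC(C)=O | intermediate
21 | 5-O-acetyl-6-{[(1S,3S)-3-acetoxy-6,6-dimethyl-2-methylidenecyclohexyl]methyl}-7,3',4'-tris-O-(tert-butyldimethylsilyl)luteolin | C=C1[C@@H](Cc2c(O[Si](C)(C)C(C)(C)C)cc3oc(-c4ccc(O[Si](C)(C)C(C)(C)C)c(O[Si](C)(C)C(C)(C)C)c4)cc(=O)c3c2OC(C)=O)C(C)(C)CC[C@@H]1OC(C)=O | intermediate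
22 | target | C=C1[C@@H](Cc2c(O)cc3oc(-c4ccc(O)c(O)c4)cc(=O)c3c2O)C(C)(C)CC[C@@H]1O | target

**Summary**

Total step count: 14. Longest linear sequence: 10 steps (steps 1 to 6, then 11 to 14); the luteolin branch is steps 7 to 10.

**Steps most likely to fail**

Step 13. With the fully decorated flavone present, TiCl4 may be sequestered by the chromone carbonyl, phenolic silyl ethers may be lost, or the cation may eliminate before ring closure; facial selectivity may also erode. The fallback closes the ring before the flavone is attached. It sets out from 11: Negishi coupling with zinc reagent 17 (Pd(OAc)2, SPhos, THF) should give allylboronate alcohol F1, and acetylation (Ac2O, pyridine, DMAP) its acetate F2. The same TiCl4 cyclisation on this small substrate, free of Lewis-basic aryl groups, should give cyclohexylmethyl boronate F3; the allylsilane, not the much weaker allylboronate, decides the site of attack. A B-alkyl Suzuki–Miyaura coupling of F3 with aryl iodide 15 (PdCl2(dppf), Ag2O, K2CO3, THF, aryl iodide in slight excess so that zerovalent palladium is consumed by oxidative addition before it can ionise the allylic acetate) comes back to the route at 21.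

Step 8. Regiocontrol between C6 and C8 may be poor, over-iodination may occur, and the 7-O-silyl group may be partly lost in methanol. The fallback installs the C6 carbon by a reaction that can only go ortho to the free 5-OH. It sets out from 13: magnesium-phenoxide-directed ortho-formylation (MgCl2, Et3N, paraformaldehyde, MeCN, reflux) should give 6-formyl compound F4, and acetylation (Ac2O, Et3N, DMAP) its 5-O-acetate F5. Brief reduction (NaBH4, THF/MeOH, −40 °C, to outrun acetyl migration) gives benzylic alcohol F6, and Appel bromination (CBr4, PPh3) gives benzylic bromide F7. Zinc insertion (Zn dust, LiCl, THF) gives benzylzinc bromide F8, whose Negishi coupling with alkenyl iodide 11 (Pd(OAc)2, SPhos, THF) comes back to the route at 19.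

Step 6. Carbomagnesiation of the secondary magnesium alkoxide may be sluggish or incomplete (simple deprotonation, recovered alkyne), and the allylsilane may suffer iododesilylation during the iodine quench. The fallback moves the carbometalation to prop-2-yn-1-ol, its best-precedented substrate, and makes the carbinol stereocentre afterwards. It sets out from 2 and 9: prop-2-yn-1-ol with 9/CuI and then I2 should give (E)-3-iodo-2-[(trimethylsilyl)methyl]prop-2-en-1-ol F9, and Dess–Martin oxidation the enal (E)-3-iodo-2-[(trimethylsilyl)methyl]prop-2-enal F10. Grignard reagent 4 (from 2) and ZnCl2 (magnesium salts removed with 1,4-dioxane) give bis(3-methoxy-3-methylbutyl)zinc F11. Its enantioselective addition to F10 catalysed by (−)-3-exo-(dimethylamino)isoborneol (toluene, 0 °C), with the alkenyl group in the role of the aryl group of an aromatic aldehyde, should give the (S)-carbinol and comes back to the route at 11.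

Further compounds
F1 | step 13 | (2E,4S)-7-methoxy-7-methyl-1-(pinacolatoboryl)-3-[(trimethylsilyl)methyl]oct-2-en-4-ol | CC1(C)OB(C/C=C(/C[Si](C)(C)C)[C@@H](O)CCC(C)(C)OC)OC1(C)C
F2 | step 13 | (2E,4S)-7-methoxy-7-methyl-1-(pinacolatoboryl)-3-[(trimethylsilyl)methyl]oct-2-en-4-yl acetate | CC1(C)OB(C/C=C(/C[Si](C)(C)C)[C@@H](OC(C)=O)CCC(C)(C)OC)OC1(C)C
F3 | step 13 | (1S,3S)-4,4-dimethyl-2-methylidene-3-[(pinacolatoboryl)methyl]cyclohexyl acetate | C=C1[C@@H](CB2OC(C)(C)C(C)(C)O2)C(C)(C)CC[C@@H]1OC(C)=O
F4 | step 8 | 6-formyl-7,3',4'-tris-O-(tert-butyldimethylsilyl)luteolin | O=Cc1c(O[Si](C)(C)C(C)(C)C)cc2oc(-c3ccc(O[Si](C)(C)C(C)(C)C)c(O[Si](C)(C)C(C)(C)C)c3)cc(=O)c2c1O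
F5 | step 8 | 5-O-acetyl-6-formyl-7,3',4'-tris-O-(tert-butyldimethylsilyl)luteolin | O=Cc1c(O[Si](C)(C)C(C)(C)C)cc2oc(-c3ccc(O[Si](C)(C)C(C)(C)C)c(O[Si](C)(C)C(C)(C)C)c3)cc(=O)c2c1OC(C)=O
F6 | step 8 | 5-O-acetyl-6-(hydroxymethyl)-7,3',4'-tris-O-(tert-butyldimethylsilyl)luteolin | OCc1c(O[Si](C)(C)C(C)(C)C)cc2oc(-c3ccc(O[Si](C)(C)C(C)(C)C)c(O[Si](C)(C)C(C)(C)C)c3)cc(=O)c2c1OC(C)=O
F7 | step 8 | 5-O-acetyl-6-(bromomethyl)-7,3',4'-tris-O-(tert-butyldimethylsilyl)luteolin | BrCc1c(O[Si](C)(C)C(C)(C)C)cc2oc(-c3ccc(O[Si](C)(C)C(C)(C)C)c(O[Si](C)(C)C(C)(C)C)c3)cc(=O)c2c1OC(C)=O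
F8 | step 8 | {[5-O-acetyl-7,3',4'-tris-O-(tert-butyldimethylsilyl)luteolin-6-yl]methyl}zinc bromide | Br[Zn]Cc1c(O[Si](C)(C)C(C)(C)C)cc2oc(-c3ccc(O[Si](C)(C)C(C)(C)C)c(O[Si](C)(C)C(C)(C)C)c3)cc(=O)c2c1OC(C)=O
F9 | step 6 | (E)-3-iodo-2-[(trimethylsilyl)methyl]prop-2-en-1-ol | C[Si](C)(C)C/C(=C/I)CO
F10 | step 6 | (E)-3-iodo-2-[(trimethylsilyl)methyl]prop-2-enal | C[Si](C)(C)C/C(=C/I)C=O
F11 | step 6 | bis(3-methoxy-3-methylbutyl)zinc | COC(C)(C)CC[Zn]CCC(C)(C)OC
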